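**Plan**

- Eudesmane numbering is used: ring A = C1–C5 and C10, ring B = C5–C10, C14 = methyl on C10, C15 = methyl on C4, C11–C13 = side chain on C7.
- Cuts, in retrosynthetic order: C11–C12 (ester carbon from CO), C4–C15 (methylene from a titanium carbene), then C5–C6 and C9–C10 together, and last C6–C7 of the diene (formyl carbon from DMF).
- The enabling feature is ring B: it has the methyl-bearing quaternary C10 at the ring fusion beside C9H2, and an oxygen on C6 beside C5. That is the pattern left by a 1-oxygenated diene (C6–C7–C8–C9) adding to the methyl-substituted C5=C10 bond of a quinone that already is ring A with oxygen at C1 and C4.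
- Forward: the diene is made in 4 steps from pentenone; the cycloaddition closes ring B onto ring A; ring A is then adjusted (C5 epimerisation, removal of C2=C3 and OMe, C1 reduction, C4 carbinol); ring B is finished (hydroboration, acetate, ketone → enol triflate → acrylate); desilylation ends the route.
- Stereochemistry: C10 (absolute) from the chiral titanium BINOLate; C6 from the endo rule; C5 by equilibration to the trans-decalin; C1 by axial hydride attack; C4 by α-face epoxidation anti to the C10 methyl followed by hydride opening; C7 and C8 by syn hydroboration on the α-face.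

Key step: step 5

Assumption: the (S)-BINOLate titanium catalyst is taken to deliver the diene to the quinone face that gives the configuration drawn; if the opposite sense is found, the (R)-ligand is used and nothing else changes.

**Route**

Step 1
Reactants: 1 (E)-pent-3-en-2-one
Product: 3 (Z)-3-bromopent-3-en-2-one, via 3,4-dibromopentan-2-one 2 (not isolated)
Conditions: Br2, CH2Cl2, 0 °C; then Et3N, 0 °C → rt
Reagents that add atoms: bromine, BrBr
Why: Bromine addition to the enone followed by E1cB loss of HBr from the acidic α-position is the standard bromination–dehydrobromination route to α-bromoenones, and the alkene geometry has no consequence later.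

Step 2
Reactants: 3 (Z)-3-bromopent-3-en-2-one
Product: 4 2-[(Z)-1-bromoprop-1-en-1-yl]-2-methyl-1,3-dioxolane
Conditions: HOCH2CH2OH, TsOH·H2O (cat.), benzene, reflux, Dean–Stark
Reagents that add atoms: ethylene glycol, OCCO
Why: Acid-catalysed ketalisation with azeotropic water removal, which α-bromoenones are known to undergo without migration of the double bond.

Step 3
Reactants: 4 2-[(Z)-1-bromoprop-1-en-1-yl]-2-methyl-1,3-dioxolane
Product: 6 (E)-2-(2-methyl-1,3-dioxolan-2-yl)but-2-enal, via α-ketal vinyllithium 5 (not isolated)
Conditions: t-BuLi (2.1 equiv), Et2O, −78 °C; DMF, −78 → 0 °C; H2O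
Reagents that add atoms: N,N-dimethylformamide, CN(C)C=O
Why: Bromine–lithium exchange at −78 °C gives the α-ketal vinyllithium (an α-acylvinyl anion equivalent), which is formylated by DMF in a Bouveault-type reaction; this avoids any enolate β to the ketal.

Step 4
Reactants: 6 (E)-2-(2-methyl-1,3-dioxolan-2-yl)but-2-enal
Product: 7 (1Z)-1-(tert-butyldimethylsilyloxy)-2-(2-methyl-1,3-dioxolan-2-yl)buta-1,3-diene (silyloxy trans to the vinyl group)
Conditions: TBSOTf, Et3N, Et2O, 0 °C → rt
Reagents that add atoms: tert-butyldimethylsilyl triflate, CC(C)(C)[Si](C)(C)OS(=O)(=O)C(F)(F)F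
Why: Soft vinylogous enolisation (O-silylation of the enal, then γ-deprotonation by the amine) gives the silyl dienol ether, and reaction through the s-trans enal should place the silyloxy group trans to the vinyl group.

Step 5
Reactants: 7 silyloxy diene; 8 2-methoxy-5-methyl-1,4-benzoquinone
Product: 9 cis-fused endo cycloadduct (5β-H; 10β-CH3; 6α-OTBS; 3-methoxy-Δ2-1,4-dione in ring A; Δ7 with the dioxolane on C7)
Conditions: TiCl2[(S)-BINOLate] (10 mol %, from TiCl2(OiPr)2 and (S)-BINOL), CH2Cl2, −30 → 0 °C
Reagents that add atoms: none
Why: A concerted, suprafacial [4+2] cycloaddition of normal electron demand in which the 1-silyloxy diene adds across the methyl-bearing C5=C10 bond of the quinone; the closest known reaction types are the chiral titanium BINOLate catalysed Diels–Alder reactions of chelating quinones with 1-oxygenated dienes and the additions of dienes to this same double bond of 2-methoxy-5-methylbenzoquinone. Ring B is closed by the cycloaddition itself, C9–C10 and C5–C6 forming in one step on one face of each partner, so no separate cyclisation mode applies. The methoxy group turns C2=C3 into a vinylogous ester and leaves C5=C10 as the only dienophilic bond, and titanium chelated between the C4 carbonyl and the C3 methoxy oxygen makes C10 the β-carbon, which bonds to the nucleophilic CH2 terminus C9 of the diene while the oxygen-bearing terminus C6 bonds to C5. The quaternary C10 is set in the absolute sense by the BINOLate ligand, which differentiates the faces of the chelated quinone; C5 is tied to C10 by suprafacial addition (H5 cis to the methyl); C6 follows from the endo transition state with the silyloxy group outside on the diene, which puts the C6 oxygen anti to H5, that is α when the methyl is β. The step thus needs site, regio, endo and enantio selectivity, secured by the methoxy group, by chelation together with the 1-oxy diene polarisation, by secondary overlap with the enedione, and by the chiral ligand.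

Step 6
Reactants: 9 cis-fused cycloadduct
Product: 10 trans-fused enedione (5α-H)
Conditions: DBU (0.2 equiv), THF, 0 °C → rt
Reagents that add atoms: none
Why: Base-catalysed epimerisation through the C4 enolate at C5, the only enolisable ring-fusion position because C10 is quaternary, should lead to the trans-decalin, expected to be the more stable isomer of such 10-methyl enediones; the mild catalytic base is chosen to keep β-loss of the C6 silanolate slow.

Step 7
Reactants: 10 trans-fused enedione
Product: 12 trans-fused saturated 1,4-dione, via 3-methoxy-1,4-dione 11 (not isolated)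
Conditions: SmI2 (5 equiv), THF/MeOH, −78 °C
Reagents that add atoms: none
Why: SmI2 first reduces the enedione C2=C3 bond and then cleaves the methoxy group, now α to the C4 ketone, by the known reductive cleavage of α-alkoxy ketones (ketyl, second electron, loss of methoxide, protonation of the samarium enolate), so C3 ends as CH2 and no stereocentre is touched.

Step 8
Reactants: 12 trans-fused 1,4-dione
Product: 13 1β,4β-diol
Conditions: NaBH4, MeOH/CH2Cl2, −20 → 0 °C
Reagents that add atoms: none
Why: Borohydride reduction in which hydride adds to C1 axially from the α-face to give the equatorial 1β-alcohol; C4, whose axial face is blocked by the syn-axial C10 methyl, should give mainly the axial 4β-alcohol, a centre that is erased again in step 10.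

Step 9
Reactants: 13 1β,4β-diol
Product: 14 1β-TBS ether with free C4 hydroxyl
Conditions: TBSCl (1.2 equiv), imidazole, DMF, rt
Reagents that add atoms: tert-butyldimethylsilyl chloride, CC(C)(C)[Si](C)(C)Cl
Why: Silylation should be selective for the equatorial C1 hydroxyl, because the C4 hydroxyl is axial, syn to the C10 methyl and flanked by the C6 silyl ether.

Step 10
Reactants: 14 1β-TBS ether
Product: 15 C4 ketone
Conditions: Dess–Martin periodinane, NaHCO3, CH2Cl2, rt
Reagents that add atoms: none
Why: Dess–Martin oxidation of the one free secondary alcohol under buffered, non-enolising conditions leaves the C5 centre next to the new ketone unchanged.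

Step 11
Reactants: 15 C4 ketone
Product: 16 4(15)-exocyclic methylene compound
Conditions: Cp2TiMe2 (3 equiv), toluene/THF, 65 °C, dark
Reagents that add atoms: dimethyltitanocene Cp2TiMe2, C[Ti](C)(C1C=CC=C1)C1C=CC=C1
Why: Non-basic carbonyl methylenation through Cp2Ti=CH2 (Petasis methylenation) avoids enolisation at C5 and β-elimination of the C6 silyl ether, which a phosphorus ylide could cause.

Step 12
Reactants: 16 4(15)-methylene compound
Product: 17 4α,15-epoxide (oxygen α, equatorial on C4)
Conditions: mCPBA, NaHCO3, CH2Cl2, 0 °C
Reagents that add atoms: 3-chloroperbenzoic acid, OOC(=O)c1cccc(Cl)c1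
Why: Prilezhaev epoxidation should select the exocyclic alkene over the ring alkene, which is deactivated by three allylic C–O bonds and is hindered; the peracid should attack the α-face, anti to the axial C10 methyl, with the C6 silyl group turned toward H6β and away from that face.

Step 13
Reactants: 17 4α,15-epoxide
Product: 18 4α-hydroxy-4β-methyl compound
Conditions: LiEt3BH, THF, 0 °C → rt
Reagents that add atoms: none
Why: Hydride opens the epoxide by SN2 attack at the primary carbon C15, which becomes the β-methyl group, while the α C4–O bond stays as the tertiary alcohol, so C4 keeps the configuration of the epoxide.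

Step 14
Reactants: 18 tertiary alcohol with ring-B alkene
Product: 20 4α,8α-diol, via C8 alkylborane 19 (not isolated)
Conditions: BH3·THF (3 equiv), THF, 0 °C → rt; then NaOH, H2O2, 0 °C
Reagents that add atoms: hydrogen peroxide, OO
Why: Hydroboration–oxidation adds boron to the less substituted C8 and hydrogen to C7 in a syn manner on the α-face, anti to the axial C10 methyl that lies 1,3 to C8, and oxidation with retention gives 8α-OH and 7α-H (side chain β, all three ring-B substituents equatorial).

Step 15
Reactants: 20 4α,8α-diol
Product: 21 8α-acetate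
Conditions: Ac2O, pyridine, DMAP (cat.), CH2Cl2, 0 °C → rt
Reagents that add atoms: acetic anhydride, CC(=O)OC(C)=O
Why: Acylation of the only secondary hydroxyl; the hindered tertiary C4 hydroxyl should not react under these conditions.

Step 16
Reactants: 21 8α-acetate
Product: 22 C7 methyl ketone
Conditions: PPTS, acetone/H2O, 55 °C
Reagents that add atoms: water, O
Why: Acid-catalysed ketal hydrolysis under conditions that secondary TBS ethers and the acetate tolerate; C7, now α to a ketone, already has the equatorial, thermodynamically preferred configuration.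

Step 17
Reactants: 22 methyl ketone
Product: 23 C4 trimethylsilyl ether
Conditions: TMSOTf, 2,6-lutidine, CH2Cl2, −78 °C
Reagents that add atoms: trimethylsilyl triflate, C[Si](C)(C)OS(=O)(=O)C(F)(F)F
Why: Silylation of the tertiary hydroxyl removes the only acidic O–H before the enolate step, and at −78 °C with a hindered pyridine base the ketone should not be converted to an enol silane.

Step 18
Reactants: 23 C4 trimethylsilyl ether
Product: 25 terminal enol triflate, via potassium enolate 24 (not isolated)
Conditions: KN(SiMe3)2 (1.1 equiv), THF, −78 °C; then 2-[N,N-bis(trifluoromethylsulfonyl)amino]-5-chloropyridine, −78 °C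
Reagents that add atoms: 2-[N,N-bis(trifluoromethylsulfonyl)amino]-5-chloropyridine, FC(F)(F)S(=O)(=O)N(c1ccc(Cl)cn1)S(=O)(=O)C(F)(F)F
Why: Kinetic deprotonation of the methyl ketone at its methyl group (less hindered than C7–H and more acidic than the acetate) followed by O-sulfonylation at −78 °C gives the 1,1-disubstituted enol triflate, and since C7–H is not removed neither C7 nor the two β-oxygen groups are put at risk.

Step 19
Reactants: 25 enol triflate
Product: 26 silyl-protected methyl acrylate
Conditions: Pd(OAc)2 (5 mol %), PPh3 (10 mol %), Et3N, CO (1 atm), MeOH/DMF, rt → 40 °C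
Reagents that add atoms: carbon monoxide, [C-]#[O+]; methanol, CO
Why: Palladium-catalysed methoxycarbonylation of an enol triflate (oxidative addition to zerovalent palladium, CO insertion, methanolysis of the acylpalladium) gives the α-substituted acrylate; loss of the trimethylsilyl group here would not matter.

Step 20
Reactants: 26 silyl-protected methyl acrylate
Product: 27 methyl 8α-acetoxy-1β,4α,6α-trihydroxyeudesm-11(13)-en-12-oate (target)
Conditions: HF·pyridine, pyridine/THF, 0 °C → rt
Reagents that add atoms: none
Why: Buffered fluoride desilylation removes the two TBS groups and the trimethylsilyl group under weakly acidic conditions, which should avoid acetate migration, ester exchange and lactonisation of the freed 6α-hydroxyl onto the acrylate.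

**Compound list**

1 | (E)-pent-3-en-2-one | C/C=C/C(C)=O | starting material
2 | 3,4-dibromopentan-2-one (racemic, formed in the flask) | CC(Br)C(Br)C(C)=O | intermediate
3 | (Z)-3-bromopent-3-en-2-one | C/C=C(\Br)C(C)=O | intermediate
4 | 2-[(Z)-1-bromoprop-1-en-1-yl]-2-methyl-1,3-dioxolane | C/C=C(\Br)C1(C)OCCO1 | intermediate
5 | [(E)-1-(2-methyl-1,3-dioxolan-2-yl)prop-1-en-1-yl]lithium (formed in the flask) | C/C=C(\[Li])C1(C)OCCO1 | intermediate
6 | (E)-2-(2-methyl-1,3-dioxolan-2-yl)but-2-enal | C/C=C(\C=O)C1(C)OCCO1 | intermediate
7 | (1Z)-1-(tert-butyldimethylsilyloxy)-2-(2-methyl-1,3-dioxolan-2-yl)buta-1,3-diene, silyloxy trans to vinyl | C=C/C(=C/O[Si](C)(C)C(C)(C)C)C1(C)OCCO1 | intermediate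
8 | 2-methoxy-5-methyl-1,4-benzoquinone | COC1=CC(=O)C(C)=CC1=O | starting material
9 | cis-fused cycloadduct: 5β-H, 10β-methyl, 6α-OTBS, 3-methoxy-Δ2-1,4-dione, Δ7 with 7-(2-methyl-1,3-dioxolan-2-yl) | C[C@@]12CC=C(C3(C)OCCO3)[C@H](O[Si](C)(C)C(C)(C)C)[C@@H]1C(=O)C(OC)=CC2=O | intermediate
10 | trans-fused enedione: as 9 but 5α-H | C[C@@]12CC=C(C3(C)OCCO3)[C@H](O[Si](C)(C)C(C)(C)C)[C@H]1C(=O)C(OC)=CC2=O | intermediate
11 | trans-fused 3-methoxy-1,4-dione (C3 epimers, formed in the flask) | C[C@@]12CC=C(C3(C)OCCO3)[C@H](O[Si](C)(C)C(C)(C)C)[C@H]1C(=O)C(OC)CC2=O | intermediate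
12 | trans-fused saturated 1,4-dione (C1 and C4 ketones, C2 and C3 CH2) | C[C@@]12CC=C(C3(C)OCCO3)[C@H](O[Si](C)(C)C(C)(C)C)[C@H]1C(=O)CCC2=O | intermediate
13 | 1β,4β-diol (4β-OH drawn as the expected major epimer; the 4α-epimer converges at 15) | C[C@@]12CC=C(C3(C)OCCO3)[C@H](O[Si](C)(C)C(C)(C)C)[C@H]1[C@@H](O)CC[C@H]2O | intermediate
14 | 1β,6α-bis(TBS) ether with free 4β-hydroxyl | C[C@@]12CC=C(C3(C)OCCO3)[C@H](O[Si](C)(C)C(C)(C)C)[C@H]1[C@@H](O)CC[C@H]2O[Si](C)(C)C(C)(C)C | intermediate
15 | C4 ketone, 1β,6α-bis(TBS) ether | C[C@@]12CC=C(C3(C)OCCO3)[C@H](O[Si](C)(C)C(C)(C)C)[C@H]1C(=O)CC[C@H]2O[Si](C)(C)C(C)(C)C | intermediate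
16 | 4(15)-methylene compound | C[C@@]12CC=C(C3(C)OCCO3)[C@H](O[Si](C)(C)C(C)(C)C)[C@H]1C(=C)CC[C@H]2O[Si](C)(C)C(C)(C)C | intermediate
17 | 4α,15-epoxide (spiro epoxide, oxygen α) | C[C@@]12CC=C(C3(C)OCCO3)[C@H](O[Si](C)(C)C(C)(C)C)[C@H]1[C@@]3(CO3)CC[C@H]2O[Si](C)(C)C(C)(C)C | intermediate
18 | 4α-hydroxy-4β-methyl compound with Δ7 alkene | C[C@@]12CC=C(C3(C)OCCO3)[C@H](O[Si](C)(C)C(C)(C)C)[C@H]1[C@](C)(O)CC[C@H]2O[Si](C)(C)C(C)(C)C | intermediate
19 | 8α-boryl intermediate (monoalkylborane, C4 oxygen as O–BH2; formed in the flask) | C[C@@]12C[C@H](B)[C@@H](C3(C)OCCO3)[C@H](O[Si](C)(C)C(C)(C)C)[C@H]1[C@](C)(OB)CC[C@H]2O[Si](C)(C)C(C)(C)C | intermediate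
20 | 4α,8α-diol with 7β-(2-methyl-1,3-dioxolan-2-yl) | C[C@@]12C[C@H](O)[C@@H](C3(C)OCCO3)[C@H](O[Si](C)(C)C(C)(C)C)[C@H]1[C@](C)(O)CC[C@H]2O[Si](C)(C)C(C)(C)C | intermediate
21 | 8α-acetate | C[C@@]12C[C@H](OC(C)=O)[C@@H](C3(C)OCCO3)[C@H](O[Si](C)(C)C(C)(C)C)[C@H]1[C@](C)(O)CC[C@H]2O[Si](C)(C)C(C)(C)C | intermediate
22 | 7β-acetyl compound (methyl ketone), 8α-acetate, free 4α-OH | C[C@@]12C[C@H](OC(C)=O)[C@@H](C(C)=O)[C@H](O[Si](C)(C)C(C)(C)C)[C@H]1[C@](C)(O)CC[C@H]2O[Si](C)(C)C(C)(C)C | intermediate
23 | methyl ketone with 4α-O-trimethylsilyl ether | C[C@@]12C[C@H](OC(C)=O)[C@@H](C(C)=O)[C@H](O[Si](C)(C)C(C)(C)C)[C@H]1[C@](C)(O[Si](C)(C)C)CC[C@H]2O[Si](C)(C)C(C)(C)C | intermediate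
24 | terminal potassium enolate of 23 (formed in the flask) | C[C@@]12C[C@H](OC(C)=O)[C@@H](C(=C)[O-])[C@H](O[Si](C)(C)C(C)(C)C)[C@H]1[C@](C)(O[Si](C)(C)C)CC[C@H]2O[Si](C)(C)C(C)(C)C.[K+] | intermediate
25 | terminal enol triflate (C11 bears OTf, C13 is =CH2) | C[C@@]12C[C@H](OC(C)=O)[C@@H](C(=C)OS(=O)(=O)C(F)(F)F)[C@H](O[Si](C)(C)C(C)(C)C)[C@H]1[C@](C)(O[Si](C)(C)C)CC[C@H]2O[Si](C)(C)C(C)(C)C | intermediate
26 | methyl 11(13)-en-12-oate with 1β,6α-bis(TBS) and 4α-trimethylsilyl ethers, 8α-acetate | C[C@@]12C[C@H](OC(C)=O)[C@@H](C(=C)C(=O)OC)[C@H](O[Si](C)(C)C(C)(C)C)[C@H]1[C@](C)(O[Si](C)(C)C)CC[C@H]2O[Si](C)(C)C(C)(C)C | intermediate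
27 | methyl 8α-acetoxy-1β,4α,6α-trihydroxyeudesm-11(13)-en-12-oate (CNP0272656.1) | C[C@@]12C[C@H](OC(C)=O)[C@@H](C(=C)C(=O)OC)[C@H](O)[C@H]1[C@](C)(O)CC[C@H]2O | target

**Totals**

Total step count: 20.
Longest linear sequence: 20 steps (1 → 27); quinone 8 is bought and enters at step 5.

**Steps most likely to fail**

1. Step 5. What may go wrong: the Lewis acid may ionise the allylic ketal or desilylate the dienol ether before cycloaddition, or the catalyst may discriminate the quinone faces poorly. Fallback: 7 and 8 are combined without catalyst (toluene, 80 °C). Site, regio and endo control are all substrate-borne and should persist, but the product is the racemate, that is 9 together with mirror-image adduct ent-9 F1. The enantiomers are separated by preparative chromatography on a chiral stationary phase. The fallback sets out from 7 and 8 and returns to the route at 9.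

2. Step 6. What may go wrong: the C4 enolate may lose the C6 silanolate (E1cB, giving a C5=C6 dienone) faster than it reprotonates, or the equilibrium may retain much cis isomer. Fallback: the equilibration is moved behind the reduction. Starting from 9, SmI2 in THF/MeOH (as in step 7) gives, through cis-fused 3-methoxy-1,4-dione F2, the cis-fused saturated 1,4-dione F3. F3 no longer carries the enedione, so it can be equilibrated at C5 with catalytic NaOMe in MeOH at low temperature to the trans-fused dione. The fallback sets out from 9 and returns at 12.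

3. Step 12. What may go wrong: facial selectivity at C4 may be poor or inverted if the C6 silyl ether closes the α-face, and the ring alkene may compete for the peracid.

**Further compounds**

F1 | step 5 | ent-9, mirror image of cycloadduct 9 | C[C@]12CC=C(C3(C)OCCO3)[C@@H](O[Si](C)(C)C(C)(C)C)[C@H]1C(=O)C(OC)=CC2=O
F2 | step 6 | cis-fused 3-methoxy-1,4-dione (5β-H, C3 epimers, formed in the flask) | C[C@@]12CC=C(C3(C)OCCO3)[C@H](O[Si](C)(C)C(C)(C)C)[C@@H]1C(=O)C(OC)CC2=O
F3 | step 6 | cis-fused saturated 1,4-dione (5β-H) | C[C@@]12CC=C(C3(C)OCCO3)[C@H](O[Si](C)(C)C(C)(C)C)[C@@H]1C(=O)CCC2=O
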